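## The problem

The target 49 is numbered along its chain: C1 (methyl), C2, C3=C4, C5 (carbinol), C6=C7(Cl), C8, C9, O10, C11 (lactone carbonyl), C12=C13, C14, C15, C16–C18, C19, C20–C22, C23, N24, C25. Ring A is the cyclopentane C19–C23, ring B the piperidine N24/C15–C19, ring C the tetrahydropyridine N24/C25/C12–C15. Three rings meet at N24, rings A and B share only the fully substituted carbon C19, and a 15-membered lactone runs from C2 (exocyclic on C23) to the ring C carboxyl C11. Five stereocentres are needed. C19, C23 and C2 are contiguous and cannot be corrected once made, so they must come from one controlled sequence in which C23 directs C19. C15 lies 1,3 to C19 across nitrogen and can be set from the C19/C23 pair, but only if hydrogen is the last group to arrive at C15. C5 is remote and needs a reagent; the alkenes must be 3Z and 6E (chlorine trans to C5). The chloro-dienol will not stand strong acid, the β,γ-unsaturated amino ester of ring C can slip into conjugation with nitrogen under strong base, the tertiary amine limits oxidants, and C2 is epimerisable whenever C3 is a carbonyl. The feature that opens the route is that C19 carries N24 and is bonded to C23: moving C23 back from C19 to C18 turns the spiro junction into a fused octahydroquinoline with a hydroxyl on C18 beside a C19=N24 imine.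

## Retrosynthesis

**C3=C4 and O10–C11.** Target 49 is taken back to the alkyne macrolactone 48 (semihydrogenation gives 3Z) and 48 to the seco acid 46 by cutting the lactone C–O bond. Closing at C3=C4 by metathesis would join two allylically branched alkenes with uncertain geometry; closing at C4–C5 would make the C5 centre inside a macrocyclisation. Lactonisation of a primary alcohol is the best-precedented closure, and the alkyne keeps the free C5 hydroxyl from competing, since its lactone would be an 11-membered cycloalkyne.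

**C4–C5.** Seco acid 46 comes from ester 45, and 45 from the tricyclic alkyne 40 and the five-carbon chloroenal 43. This cut separates the remote C5 centre from the core and puts it under ligand control. A Wittig cut at C3=C4 would need a β-oxygenated ylide. The forward step must add an alkynylzinc to a β-chloroenal without touching the ester or amine.

**The chloroenal.** 43 comes from vinyl iodide 42 by formylation, and 42 from but-3-yn-1-yl acetate 41 by anti iodochlorination. Hydrochlorination of an ynoate would give the other geometry (chlorine cis to the carbonyl). The anti addition of I–Cl puts C5 and C8 cis in two steps.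

**Ring C.** Alkyne 40 is the one-carbon homologue of aldehyde 38, which comes from silyl ether 36. Ring C of 36 is cut at N24–C25 and C12=C13, giving amine 33 and methyl 2-(bromomethyl)acrylate 34 through diene 35. Alkylation with a reactive allylic bromide and ring-closing metathesis to a six-membered enoate are both routine. The cut leaves a spiro amine with one allyl group.

**C15.** Amine 33 is traced through the ketimine 32 to the allyl amine 30, to aldimine 28 and to the unsubstituted spiro amine 26. A carbon nucleophile adding to a C15=N24 imine should enter axially on the face of C20, away from the C2 branch that leans over nitrogen. That would place C14 trans to C23, the wrong side. Hydride follows the same preference and then gives the right side. The allyl group is therefore added without regard to configuration, and C15 is re-oxidised and reduced. Because C19 has no hydrogen, both oxidations can only go toward C15.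

**C18 oxygen and the nitrogen protecting group.** Amine 26 comes from the N-allyloxycarbonyl ketone 22 by way of enol triflate 24 and alkene 25. A hydrazone-based deoxygenation was set aside because an α-amino hydrazone can expel nitrogen under base. The zerovalent palladium/formate reduction of the triflate also cleaves the allyl carbamate.

**C19–C23 (key).** Ketone 22 is cut at C19–C23 and the bond is returned to C18, giving hydroxy imine 19 and allyl chloroformate 20. One 1,2-shift makes ring A, the spiro centre and its configuration. The precursor is a fused bicycle with two ring stereocentres instead of an aza-quaternary spirocycle. The forward step asks that C23, not C17, migrates and stays on its face.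

**C18–O and C19=N24.** Hydroxy imine 19 comes from imine 17 by autoxidation at the ring-fusion carbon, anti to the branch. Imine 17 comes from the Boc-amino ketone 15 by deprotection and condensation. The silyl ether is tert-butyldiphenylsilyl (TBDPS) so that it survives trifluoroacetic acid and camphorsulfonic acid.

**C2–C23.** Ketone 15 derives from acid 11 through diol 13 and silyl ether 14. Acid 11 is cut at C2–C23 to propanoate 8 (Ireland–Claisen rearrangement). This single sigmatropic step sets both stereocentres from one carbinol. An alkylation approach would need two separate controls.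

**C17–C18 and the carbinol.** Ester 8 comes from allylic alcohol 6 and propanoyl chloride 7. Alcohol 6 comes from iodo alcohol 3 and tert-butyl allylcarbamate 4 through borane 5 (B-alkyl Suzuki coupling). Alcohol 3 comes from iodoenone 2 and cyclohex-2-en-1-one 1 by iodination and CBS reduction.

## Roads not taken

Alternative 1: The C19–N24 bond is cut and made by C–H amidation. The dioxazolone A1, a trans-1,2-disubstituted cyclopentane, would lose CO2 on Cp*IrCl[8-(methoxycarbonylamido)quinoline] activated with NaBArF4. The acyl nitrenoid would insert into the tertiary C19–H bond with retention and close the cis-fused γ-lactam A2 (N24, C3, C2, C23, C19). Its merit is that the aza-quaternary centre comes from an ordinary C–H stereocentre, and insertion chemistry of this kind has better precedent than the key step chosen here. Its weak points are three. The secondary C22–H bonds are also γ to the nitrenoid and less hindered than C19–H. All three stereocentres of A1 must be set separately on a cyclopentane. In A2, C3 is locked to N24 as a lactam that must be opened again before C3 can become the alkene carbon. Up to the spiro amine this road is probably as short as the chosen one. The chosen plan sets against it that C2 and C23 come from one rearrangement, C19 follows from them stereospecifically, and ring B is formed in the same step instead of by a later alkylation.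

Alternative 2: N24–C25 and C14–C15 are cut together. Heating the imine–sulfolene ester A3 would release SO2 and a 2-(alkoxycarbonyl)diene. The imine nitrogen would add to C25 and the dienolate would close onto C15, forming ring C and the macrocycle at once to give the silyl ether A4 of the target. This would be two or three steps shorter at the end, needs neither metathesis nor lactonisation, and the tether from the C23 side might even deliver C14 to the correct face of C15; in step economy and possibly in C15 control it is the better plan. Against it: the nucleophile is a hindered, unactivated imine nitrogen next to a quaternary carbon, and its first bond must close a 15-membered ring. The free diene dimerises readily, and the C15 configuration is decided inside this one unprecedented event on the most valuable intermediate. The chosen plan forms the same bonds one at a time by precedented reactions and fixes C15 by hydride delivery.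

Alternative 3: The C18–C19 bond is cut. Fe(acac)3 and PhSiH3 would transfer a hydrogen atom to C20 of the enecarbamate A5, and the tertiary α-amino radical at C19 would add to the CH2 end of the tethered vinyl sulfone to give the spirocycle A6. The radical coupling class is well established for quaternary centres and is milder than anything in the chosen route up to that point; attack anti to the C2 branch would also give the right C19 configuration. Its weak points are that C23 of A5 is allylic to the enecarbamate and was next to a carbonyl or iminium carbon at every earlier stage. The C2/C23 relationship therefore rests on an epimerisable centre, and the enecarbamate can also form toward C23. A6 is a pair of sulfone epimers that needs a desulfonylation, and the methyl carbamate is hard to remove. The chosen plan sets against the better precedent of this bond formation that none of its stereocentres is ever epimerisable before the spiro centre exists.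

Key step: step 11

Assumption (chemistry): the (R,R) enantiomer of ProPhenol is taken as the one that gives the 5S carbinol 45; if the sense is the reverse, the (S,S) ligand is used in step 25 and nothing else changes.

Abbreviations: TBDPS = tert-butyldiphenylsilyl; Boc = tert-butoxycarbonyl; DBU = 1,8-diazabicyclo[5.4.0]undec-7-ene; "C2 branch" = (2R)-1-(TBDPS-oxy)propan-2-yl. Descriptors given with atom numbers (2R, 15R and so on) use the target numbering.

Step 1
Reactants: 1 cyclohex-2-en-1-one
Product: 2 2-iodocyclohex-2-en-1-one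
Conditions: I2, pyridine, CH2Cl2, 0 °C → rt
Reagents that add atoms: iodine, [I][I]
Why: α-Iodination of an enone by conjugate addition of pyridine, iodination of the enolate and elimination; standard for cyclohexenone.

Step 2
Reactants: 2 2-iodocyclohex-2-en-1-one
Product: 3 (1R)-2-iodocyclohex-2-en-1-ol
Conditions: (S)-2-methyl-CBS-oxazaborolidine (10 mol %), BH3·SMe2, THF, −20 °C
Reagents that add atoms: none
Why: CBS reduction; the iodoalkene carbon acts as the large carbonyl substituent, so the (S) catalyst should deliver hydride to the face that gives the 1R carbinol, the source of all core stereochemistry.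

Step 3
Reactants: 3 (1R)-2-iodocyclohex-2-en-1-ol; 4 tert-butyl N-(prop-2-en-1-yl)carbamate
Product: 6 tert-butyl N-{3-[(6R)-6-hydroxycyclohex-1-en-1-yl]propyl}carbamate, via B-alkyl-9-BBN 5 (not isolated)
Conditions: 4, 9-BBN, THF, 0 °C → rt; then 3, PdCl2(dppf) (5 mol %), AsPh3, Cs2CO3, DMF–H2O, rt
Reagents that add atoms: none
Why: Anti-Markovnikov hydroboration followed by B-alkyl Suzuki–Miyaura coupling with the vinyl iodide; the free allylic hydroxyl is tolerated and the carbinol centre is not touched.

Step 4
Reactants: 6 tert-butyl N-{3-[(6R)-6-hydroxycyclohex-1-en-1-yl]propyl}carbamate; 7 propanoyl chloride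
Product: 8 (1R)-2-{3-[(tert-butoxycarbonyl)amino]propyl}cyclohex-2-en-1-yl propanoate
Conditions: pyridine, 4-(dimethylamino)pyridine (cat.), CH2Cl2, 0 °C
Reagents that add atoms: none
Why: Acylation of a secondary allylic alcohol; the carbamate N–H does not compete under these conditions.

Step 5
Reactants: 8 (1R)-2-{3-[(tert-butoxycarbonyl)amino]propyl}cyclohex-2-en-1-yl propanoate
Product: 11 (2R)-2-[(1R)-2-{3-[(tert-butoxycarbonyl)amino]propyl}cyclohex-2-en-1-yl]propanoic acid, via silyl ketene acetal 9 (not isolated), via silyl ester 10 (not isolated)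
Conditions: LiN(iPr)2 (2.3 equiv), Me3SiCl, THF, −78 °C; then rt → 60 °C; 1 M HCl work-up
Reagents that add atoms: none
Why: Ireland–Claisen rearrangement; LiN(iPr)2 in THF gives the (E)-silyl ketene acetal, which should react through the chair transition state because the boat would push the enolate methyl over ring carbon C22. The new bond forms on the face from which the C–O bond leaves (C23), and the acetal geometry sets C2.

Step 6
Reactants: 11 (2R)-2-[(1R)-2-{3-[(tert-butoxycarbonyl)amino]propyl}cyclohex-2-en-1-yl]propanoic acid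
Product: 13 tert-butyl N-(3-{(6R)-2-hydroxy-6-[(2R)-1-hydroxypropan-2-yl]cyclohexyl}propyl)carbamate (ring C1/C2 diastereomers), via organoborane 12 (not isolated)
Conditions: BH3·SMe2 (4 equiv), THF, 0 °C → rt; then NaOH, H2O2, 0 °C → rt
Reagents that add atoms: hydrogen peroxide, OO
Why: Borane reduces the acid to the primary alcohol and hydroborates the trisubstituted alkene with boron at C19 (anti-Markovnikov); oxidation gives the C19 carbinol. The new C18 and C19 centres need no control because both are erased later.

Step 7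
Reactants: 13 tert-butyl N-(3-{(6R)-2-hydroxy-6-[(2R)-1-hydroxypropan-2-yl]cyclohexyl}propyl)carbamate
Product: 14 tert-butyl N-(3-{(6R)-2-hydroxy-6-[(2R)-1-(TBDPS-oxy)propan-2-yl]cyclohexyl}propyl)carbamate
Conditions: tBuPh2SiCl (1.05 equiv), imidazole, CH2Cl2, 0 °C
Reagents that add atoms: tert-butyl(chloro)diphenylsilane, CC(C)(C)[Si](Cl)(c1ccccc1)c1ccccc1
Why: Selective silylation of the primary hydroxyl over the hindered ring carbinol; TBDPS is chosen to survive the acids of steps 9 and 11.

Step 8
Reactants: 14 tert-butyl N-(3-{(6R)-2-hydroxy-6-[(2R)-1-(TBDPS-oxy)propan-2-yl]cyclohexyl}propyl)carbamate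
Product: 15 tert-butyl N-(3-{(2R)-6-oxo-2-[(2R)-1-(TBDPS-oxy)propan-2-yl]cyclohexyl}propyl)carbamate (C18 epimers)
Conditions: Dess–Martin periodinane, NaHCO3, CH2Cl2, rt
Reagents that add atoms: none
Why: Dess–Martin oxidation of the secondary alcohol to the C19 ketone; the epimerisable C18 centre is of no consequence.

Step 9
Reactants: 15 tert-butyl N-(3-{(2R)-6-oxo-2-[(2R)-1-(TBDPS-oxy)propan-2-yl]cyclohexyl}propyl)carbamate
Product: 17 (5S)-5-[(2R)-1-(TBDPS-oxy)propan-2-yl]-2,3,4,4a,5,6,7,8-octahydroquinoline (C4a epimers), via ammonium trifluoroacetate 16 (not isolated)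
Conditions: CF3CO2H–CH2Cl2 (1:4), 0 °C; evaporate; aq. NaHCO3, CH2Cl2, argon
Reagents that add atoms: none
Why: Acidolysis of the Boc group, then spontaneous condensation of the primary amine with the ketone to the six-membered cyclic imine; kept under argon because the product autoxidises.

Step 10
Reactants: 17 (5S)-5-[(2R)-1-(TBDPS-oxy)propan-2-yl]-2,3,4,4a,5,6,7,8-octahydroquinoline
Product: 19 (4aR,5R)-5-[(2R)-1-(TBDPS-oxy)propan-2-yl]-3,4,5,6,7,8-hexahydro-2H-quinolin-4a-ol, via hydroperoxide 18 (not isolated)
Conditions: O2 (1 atm), hexane–EtOAc, rt; then PPh3, 0 °C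
Reagents that add atoms: dioxygen, O=O
Why: Autoxidation of the enamine tautomer at the ring-fusion carbon, a known reaction of the parent octahydroquinoline, followed by phosphine reduction of the hydroperoxide. In the enamine the C2 branch on C23 should stand pseudoaxial to avoid allylic strain with C17, so oxygen should enter C18 on the opposite face.

Step 11
Reactants: 19 (4aR,5R)-5-[(2R)-1-(TBDPS-oxy)propan-2-yl]-3,4,5,6,7,8-hexahydro-2H-quinolin-4a-ol; 20 prop-2-en-1-yl carbonochloridate (allyl chloroformate)
Product: 22 prop-2-en-1-yl (1R,5R)-10-oxo-1-[(2R)-1-(TBDPS-oxy)propan-2-yl]-6-azaspiro[4.5]decane-6-carboxylate, via N-acyliminium chloride 21 (not isolated)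
Conditions: 20 (1.1 equiv), CH2Cl2, −78 → 0 °C; then camphor-10-sulfonic acid (1 equiv), 0 °C → rt; aq. NaHCO3
Reagents that add atoms: none
Why: Proposed new method: acylation of the imine nitrogen by 20 gives the N-acyliminium ion 21 (any enecarbamate or α-chloro carbamate that forms is returned to 21 by the sulfonic acid); as the C18 oxygen donates toward C18, C23 slides from C18 to C19 across one face of the iminium ion, and loss of HCl leaves the C18 ketone and a neutral carbamate. The closest known reaction type is the α-iminol (aza-semipinacol) rearrangement, whose fused-to-spiro ring-contracting form is established for hydroxyindolenines; the acid-promoted shift onto an N-acyliminium carbon is known in the ring-expanding direction. Ring A is not closed by a cyclisation but by ring contraction through a three-centre bridged transition state in which C23 spans C18 and C19, so no exo or endo mode applies. The new stereocentre C19 is controlled by the C18 carbinol: C23 remains on the face of the iminium plane opposite to oxygen, so a hydroxyl anti to the C2 branch puts N24 cis to that branch on ring A, and C23 keeps its configuration. The step needs migration of C23 and not C17; the substrate secures this because the C18–C23 bond stands roughly 50° out of the iminium plane whereas C18–C17, tied into ring B, lies almost in it, and because C23 is the more substituted carbon. It also needs N-acylation before O-acylation, which a nucleophilic imine nitrogen beside a hindered tertiary alcohol should give. The exchange of a cation for a carbamate and a C=O bond should more than pay for the strain of going from a six- to a five-membered carbocycle.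

Step 12
Reactants: 22 prop-2-en-1-yl (1R,5R)-10-oxo-1-[(2R)-1-(TBDPS-oxy)propan-2-yl]-6-azaspiro[4.5]decane-6-carboxylate
Product: 24 prop-2-en-1-yl (1R,5R)-1-[(2R)-1-(TBDPS-oxy)propan-2-yl]-10-{[(trifluoromethyl)sulfonyl]oxy}-6-azaspiro[4.5]dec-9-ene-6-carboxylate, via potassium enolate 23 (not isolated)
Conditions: KN(SiMe3)2, THF, −78 °C; then PhNTf2, −78 → 0 °C
Reagents that add atoms: N-phenylbis(trifluoromethanesulfonimide), O=S(=O)(N(c1ccccc1)S(=O)(=O)C(F)(F)F)C(F)(F)F
Why: Enol triflate formation; only C17 carries α-hydrogens, so the enolate is regiodefined.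

Step 13
Reactants: 24 prop-2-en-1-yl (1R,5R)-1-[(2R)-1-(TBDPS-oxy)propan-2-yl]-10-{[(trifluoromethyl)sulfonyl]oxy}-6-azaspiro[4.5]dec-9-ene-6-carboxylate
Product: 25 (1R,5S)-1-[(2R)-1-(TBDPS-oxy)propan-2-yl]-6-azaspiro[4.5]dec-9-ene
Conditions: Pd(OAc)2 (10 mol %), PPh3, HCO2H, Et3N, DMF, 60 °C
Reagents that add atoms: none
Why: Palladium-catalysed formate reduction of the enol triflate to the alkene; the same catalyst and hydride source cleave the allyl carbamate by allyl transfer and decarboxylation, so the C18 oxygen and the nitrogen protecting group leave together.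

Step 14
Reactants: 25 (1R,5S)-1-[(2R)-1-(TBDPS-oxy)propan-2-yl]-6-azaspiro[4.5]dec-9-ene
Product: 26 (1R,5S)-1-[(2R)-1-(TBDPS-oxy)propan-2-yl]-6-azaspiro[4.5]decane
Conditions: H2 (1 atm), Pd/C, EtOAc, rt
Reagents that add atoms: none
Why: Hydrogenation of the only alkene; no stereocentre is formed.

Step 15
Reactants: 26 (1R,5S)-1-[(2R)-1-(TBDPS-oxy)propan-2-yl]-6-azaspiro[4.5]decane
Product: 28 (1R,5S)-1-[(2R)-1-(TBDPS-oxy)propan-2-yl]-6-azaspiro[4.5]dec-6-ene, via N-chloroamine 27 (not isolated)
Conditions: N-chlorosuccinimide, CH2Cl2, 0 °C; then DBU, 0 °C → rt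
Reagents that add atoms: none
Why: N-Chlorination and base-induced dehydrochlorination to the cyclic imine; C19 has no hydrogen, so elimination can only give the C15 aldimine, and the quaternary neighbour prevents trimerisation.

Step 16
Reactants: 28 (1R,5S)-1-[(2R)-1-(TBDPS-oxy)propan-2-yl]-6-azaspiro[4.5]dec-6-ene; 29 allylmagnesium bromide
Product: 30 (1R,5S)-7-(prop-2-en-1-yl)-1-[(2R)-1-(TBDPS-oxy)propan-2-yl]-6-azaspiro[4.5]decane (C7 epimers)
Conditions: Et2O, −78 → 0 °C; aq. NH4Cl
Reagents that add atoms: none
Why: Grignard addition to the aldimine installs C14–C13 and the terminal alkene; the configuration at C15 is not relied on, since both epimers converge in step 17 (the epimer with allyl cis to C20 is expected to dominate).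

Step 17
Reactants: 30 (1R,5S)-7-(prop-2-en-1-yl)-1-[(2R)-1-(TBDPS-oxy)propan-2-yl]-6-azaspiro[4.5]decane
Product: 33 (1R,5S,7R)-7-(prop-2-en-1-yl)-1-[(2R)-1-(TBDPS-oxy)propan-2-yl]-6-azaspiro[4.5]decane, via N-chloroamine 31 (not isolated), via ketimine 32 (not isolated)
Conditions: N-chlorosuccinimide, CH2Cl2, −20 °C; DBU, −20 → 0 °C; then NaBH4, MeOH, −40 °C
Reagents that add atoms: none
Why: A second N-chlorination and elimination, again possible only toward C15, gives the ketimine, and borohydride reduces it. Hydride should add axially on the face of the C20 methylene, away from the C2 branch that leans over nitrogen, leaving the allyl group equatorial and cis to C23 (the known cis-selective reduction of 2,6-disubstituted cyclic imines).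

Step 18
Reactants: 33 (1R,5S,7R)-7-(prop-2-en-1-yl)-1-[(2R)-1-(TBDPS-oxy)propan-2-yl]-6-azaspiro[4.5]decane; 34 methyl 2-(bromomethyl)prop-2-enoate
Product: 35 methyl 2-({(1R,5S,7R)-7-(prop-2-en-1-yl)-1-[(2R)-1-(TBDPS-oxy)propan-2-yl]-6-azaspiro[4.5]decan-6-yl}methyl)prop-2-enoate
Conditions: K2CO3, MeCN, 50 °C
Reagents that add atoms: none
Why: N-Alkylation with a highly reactive allylic bromide (direct or conjugate displacement gives the same product), which is what the hindered secondary amine requires; forms N24–C25.

Step 19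
Reactants: 35 methyl 2-({(1R,5S,7R)-7-(prop-2-en-1-yl)-1-[(2R)-1-(TBDPS-oxy)propan-2-yl]-6-azaspiro[4.5]decan-6-yl}methyl)prop-2-enoate
Product: 36 tricyclic methyl ester (rings A–C; N24–C25H2–C12(CO2Me)=C13H–C14H2–C15; C3 as CH2O-TBDPS; 2R,15R,19S,23R)
Conditions: second-generation Hoveyda–Grubbs catalyst (10 mol %), camphor-10-sulfonic acid (1.1 equiv), toluene (5 mM), 80 °C; aq. NaHCO3
Reagents that add atoms: none
Why: Ring-closing metathesis of the allyl group with the 1,1-disubstituted acrylate closes the six-membered ring C and places the C12=C13 double bond; the amine is protonated to keep it off ruthenium.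

Step 20
Reactants: 36 tricyclic methyl ester (C3 as CH2O-TBDPS)
Product: 37 tricyclic hydroxy ester (C3 as CH2OH; 2R,15R,19S,23R)
Conditions: Bu4NF, AcOH, THF, rt
Reagents that add atoms: none
Why: Fluoride cleavage of the silyl ether, buffered so that the methyl ester and the ring C alkene position are not disturbed.

Step 21
Reactants: 37 tricyclic hydroxy ester
Product: 38 tricyclic aldehyde (C3 as CHO; 2R,15R,19S,23R)
Conditions: Dess–Martin periodinane, NaHCO3, CH2Cl2, 0 °C
Reagents that add atoms: none
Why: Buffered Dess–Martin oxidation is compatible with the tertiary amine and gives the α-branched aldehyde without base; it is used at once to protect C2.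

Step 22
Reactants: 38 tricyclic aldehyde; 39 dimethyl (1-diazo-2-oxopropyl)phosphonate
Product: 40 tricyclic alkyne (C2–C3≡C4H; 2R,15R,19S,23R)
Conditions: K2CO3, MeOH, 0 °C → rt
Reagents that add atoms: none
Why: Ohira–Bestmann (Seyferth–Gilbert) homologation adds C4 and gives the terminal alkyne; α-alkyl-branched aldehydes normally pass without epimerisation, and methanol matches the methyl ester.

Step 23
Reactants: 41 but-3-yn-1-yl acetate
Product: 42 (3E)-3-chloro-4-iodobut-3-en-1-yl acetate
Conditions: ICl, CH2Cl2, −78 → 0 °C, dark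
Reagents that add atoms: iodine monochloride, ClI
Why: Anti iodochlorination of a terminal alkyne: iodine goes to the terminal carbon, chloride opens the iodonium ion at the internal carbon from the opposite side, so iodine (later C5) is cis to C8 and trans to chlorine.

Step 24
Reactants: 42 (3E)-3-chloro-4-iodobut-3-en-1-yl acetate
Product: 43 (3E)-3-chloro-5-oxopent-3-en-1-yl acetate
Conditions: CO (3 atm), Bu3SnH (slow addition), Pd(PPh3)4 (5 mol %), toluene, 50 °C
Reagents that add atoms: carbon monoxide, [C-]#[O+]
Why: Palladium-catalysed reductive carbonylation (formylation) of the vinyl iodide with retention of geometry; the C–Cl bond does not add to palladium, and a chlorine trans to palladium cannot undergo syn β-elimination.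

Step 25
Reactants: 40 tricyclic alkyne; 43 (3E)-3-chloro-5-oxopent-3-en-1-yl acetate
Product: 45 propargylic alcohol (C4–C5 joined; C5–OH; C9–OAc; methyl ester; 2R,5S,15R,19S,23R; 6E), via methylzinc acetylide 44 (not isolated)
Conditions: 40, Me2Zn (3 equiv), (R,R)-ProPhenol (20 mol %), Ph3PO (40 mol %), toluene, 0 °C; then 43 (2 equiv, slow addition), 4 °C
Reagents that add atoms: none
Why: Zinc–ProPhenol catalysed alkynylation of an α,β-unsaturated aldehyde; the dinuclear zinc catalyst alone sets C5, which is too remote for substrate control, and zinc acetylides leave the two esters and the vinyl chloride alone.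

Step 26
Reactants: 45 propargylic alcohol
Product: 46 seco acid (C11 CO2H; C9–OH; C5–OH; 2R,5S,15R,19S,23R)
Conditions: LiOH, THF–MeOH–H2O, 0 °C → rt; adjust to pH 6
Reagents that add atoms: lithium hydroxide, [Li+].[OH-]
Why: Saponification removes the acetate and the methyl ester in one operation; the mild hydroxide conditions are chosen so that the ring C double bond does not move into conjugation with nitrogen.

Step 27
Reactants: 46 seco acid
Product: 48 alkyne macrolactone (O10–C11 closed; C3≡C4; 2R,5S,15R,19S,23R), via mixed anhydride 47 (not isolated)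
Conditions: 2-methyl-6-nitrobenzoic anhydride, 4-(dimethylamino)pyridine, CH2Cl2 (1 mM, slow addition of 46), rt
Reagents that add atoms: none
Why: Shiina macrolactonisation; the primary C9 hydroxyl should acylate in preference to the hindered C5 carbinol, whose lactone would be an 11-membered ring containing the alkyne.

Step 28
Reactants: 48 alkyne macrolactone
Product: 49 target macrolactone (2S,5R,15R,19S,23R; 3Z,6E)
Conditions: H2 (1 atm), Pd/CaCO3 poisoned with Pb(OAc)2, quinoline, EtOAc, rt, stopped at 1 equiv
Reagents that add atoms: none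
Why: Lindlar semihydrogenation adds hydrogen syn to the alkyne and gives the 3Z alkene; the trisubstituted enoate and the chloroalkene are expected to survive. The descriptors at C2 and C5 change only through priorities.

## Compound list

1 | cyclohex-2-en-1-one | O=C1C=CCCC1 | starting material
2 | 2-iodocyclohex-2-en-1-one | O=C1C(I)=CCCC1 | intermediate
3 | (1R)-2-iodocyclohex-2-en-1-ol | O[C@@H]1CCCC=C1I | intermediate
4 | tert-butyl N-(prop-2-en-1-yl)carbamate | C=CCNC(=O)OC(C)(C)C | starting material
5 | tert-butyl N-[3-(9-borabicyclo[3.3.1]nonan-9-yl)propyl]carbamate | CC(C)(C)OC(=O)NCCCB1C2CCCC1CCC2 | intermediate (not isolated)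
6 | tert-butyl N-{3-[(6R)-6-hydroxycyclohex-1-en-1-yl]propyl}carbamate | O[C@@H]1CCCC=C1CCCNC(=O)OC(C)(C)C | intermediate
7 | propanoyl chloride | CCC(Cl)=O | starting material
8 | (1R)-2-{3-[(tert-butoxycarbonyl)amino]propyl}cyclohex-2-en-1-yl propanoate | CCC(=O)O[C@@H]1CCCC=C1CCCNC(=O)OC(C)(C)C | intermediate
9 | (E)-trimethylsilyl ketene acetal of 8, carbamate nitrogen silylated (methyl trans to OSiMe3) | C/C=C(/O[Si](C)(C)C)O[C@@H]1CCCC=C1CCCN([Si](C)(C)C)C(=O)OC(C)(C)C | intermediate (not isolated)
10 | trimethylsilyl (2R)-2-[(1R)-2-{3-[(tert-butoxycarbonyl)(trimethylsilyl)amino]propyl}cyclohex-2-en-1-yl]propanoate | C[C@@H](C(=O)O[Si](C)(C)C)[C@H]1CCCC=C1CCCN([Si](C)(C)C)C(=O)OC(C)(C)C | intermediate (not isolated)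
11 | (2R)-2-[(1R)-2-{3-[(tert-butoxycarbonyl)amino]propyl}cyclohex-2-en-1-yl]propanoic acid | C[C@@H](C(=O)O)[C@H]1CCCC=C1CCCNC(=O)OC(C)(C)C | intermediate
12 | organoborane from 11 (alkylborane at C19, alkoxyborane at C3–O; drawn as the monomeric BH2 species) | C[C@@H](COB)[C@H]1CCCC(B)C1CCCNC(=O)OC(C)(C)C | intermediate (not isolated)
13 | tert-butyl N-(3-{(6R)-2-hydroxy-6-[(2R)-1-hydroxypropan-2-yl]cyclohexyl}propyl)carbamate (ring C1/C2 unassigned) | C[C@@H](CO)[C@H]1CCCC(O)C1CCCNC(=O)OC(C)(C)C | intermediate
14 | tert-butyl N-(3-{(6R)-2-hydroxy-6-[(2R)-1-(TBDPS-oxy)propan-2-yl]cyclohexyl}propyl)carbamate | C[C@@H](CO[Si](c1ccccc1)(c1ccccc1)C(C)(C)C)[C@H]1CCCC(O)C1CCCNC(=O)OC(C)(C)C | intermediate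
15 | tert-butyl N-(3-{(2R)-6-oxo-2-[(2R)-1-(TBDPS-oxy)propan-2-yl]cyclohexyl}propyl)carbamate (C18 epimers) | C[C@@H](CO[Si](c1ccccc1)(c1ccccc1)C(C)(C)C)[C@H]1CCCC(=O)C1CCCNC(=O)OC(C)(C)C | intermediate
16 | 3-{(2R)-6-oxo-2-[(2R)-1-(TBDPS-oxy)propan-2-yl]cyclohexyl}propan-1-aminium trifluoroacetate | C[C@@H](CO[Si](c1ccccc1)(c1ccccc1)C(C)(C)C)[C@H]1CCCC(=O)C1CCC[NH3+].[O-]C(=O)C(F)(F)F | intermediate (not isolated)
17 | (5S)-5-[(2R)-1-(TBDPS-oxy)propan-2-yl]-2,3,4,4a,5,6,7,8-octahydroquinoline (C4a epimers; C8a=N imine) | C[C@@H](CO[Si](c1ccccc1)(c1ccccc1)C(C)(C)C)[C@H]1CCCC2=NCCCC12 | intermediate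
18 | (4aR,5R)-4a-hydroperoxy-5-[(2R)-1-(TBDPS-oxy)propan-2-yl]-3,4,5,6,7,8-hexahydro-2H-quinoline | C[C@@H](CO[Si](c1ccccc1)(c1ccccc1)C(C)(C)C)[C@H]1CCCC2=NCCC[C@@]12OO | intermediate (not isolated)
19 | (4aR,5R)-5-[(2R)-1-(TBDPS-oxy)propan-2-yl]-3,4,5,6,7,8-hexahydro-2H-quinolin-4a-ol (4a-hydroxy octahydroquinoline imine) | C[C@@H](CO[Si](c1ccccc1)(c1ccccc1)C(C)(C)C)[C@H]1CCCC2=NCCC[C@@]12O | intermediate
20 | prop-2-en-1-yl carbonochloridate (allyl chloroformate) | C=CCOC(Cl)=O | starting material
21 | N-(allyloxycarbonyl)iminium chloride of 19 | C[C@@H](CO[Si](c1ccccc1)(c1ccccc1)C(C)(C)C)[C@H]1CCCC2=[N+](C(=O)OCC=C)CCC[C@@]12O.[Cl-] | intermediate (not isolated)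
22 | prop-2-en-1-yl (1R,5R)-10-oxo-1-[(2R)-1-(TBDPS-oxy)propan-2-yl]-6-azaspiro[4.5]decane-6-carboxylate | C[C@@H](CO[Si](c1ccccc1)(c1ccccc1)C(C)(C)C)[C@H]1CCC[C@@]12N(C(=O)OCC=C)CCCC2=O | intermediate
23 | potassium enolate of 22 (C17=C18–O−) | C[C@@H](CO[Si](c1ccccc1)(c1ccccc1)C(C)(C)C)[C@H]1CCC[C@@]12N(C(=O)OCC=C)CCC=C2[O-].[K+] | intermediate (not isolated)
24 | prop-2-en-1-yl (1R,5R)-1-[(2R)-1-(TBDPS-oxy)propan-2-yl]-10-{[(trifluoromethyl)sulfonyl]oxy}-6-azaspiro[4.5]dec-9-ene-6-carboxylate | C[C@@H](CO[Si](c1ccccc1)(c1ccccc1)C(C)(C)C)[C@H]1CCC[C@@]12N(C(=O)OCC=C)CCC=C2OS(=O)(=O)C(F)(F)F | intermediate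
25 | (1R,5S)-1-[(2R)-1-(TBDPS-oxy)propan-2-yl]-6-azaspiro[4.5]dec-9-ene | C[C@@H](CO[Si](c1ccccc1)(c1ccccc1)C(C)(C)C)[C@H]1CCC[C@@]12NCCC=C2 | intermediate
26 | (1R,5S)-1-[(2R)-1-(TBDPS-oxy)propan-2-yl]-6-azaspiro[4.5]decane | C[C@@H](CO[Si](c1ccccc1)(c1ccccc1)C(C)(C)C)[C@H]1CCC[C@@]12NCCCC2 | intermediate
27 | (1R,5S)-6-chloro-1-[(2R)-1-(TBDPS-oxy)propan-2-yl]-6-azaspiro[4.5]decane | C[C@@H](CO[Si](c1ccccc1)(c1ccccc1)C(C)(C)C)[C@H]1CCC[C@@]12N(Cl)CCCC2 | intermediate (not isolated)
28 | (1R,5S)-1-[(2R)-1-(TBDPS-oxy)propan-2-yl]-6-azaspiro[4.5]dec-6-ene | C[C@@H](CO[Si](c1ccccc1)(c1ccccc1)C(C)(C)C)[C@H]1CCC[C@@]12N=CCCC2 | intermediate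
29 | allylmagnesium bromide | C=CC[Mg]Br | starting material
30 | (1R,5S)-7-(prop-2-en-1-yl)-1-[(2R)-1-(TBDPS-oxy)propan-2-yl]-6-azaspiro[4.5]decane (C7 epimers) | C[C@@H](CO[Si](c1ccccc1)(c1ccccc1)C(C)(C)C)[C@H]1CCC[C@@]12NC(CC=C)CCC2 | intermediate
31 | (1R,5S)-6-chloro-7-(prop-2-en-1-yl)-1-[(2R)-1-(TBDPS-oxy)propan-2-yl]-6-azaspiro[4.5]decane (C7 epimers) | C[C@@H](CO[Si](c1ccccc1)(c1ccccc1)C(C)(C)C)[C@H]1CCC[C@@]12N(Cl)C(CC=C)CCC2 | intermediate (not isolated)
32 | (1R,5S)-7-(prop-2-en-1-yl)-1-[(2R)-1-(TBDPS-oxy)propan-2-yl]-6-azaspiro[4.5]dec-6-ene | C[C@@H](CO[Si](c1ccccc1)(c1ccccc1)C(C)(C)C)[C@H]1CCC[C@@]12N=C(CC=C)CCC2 | intermediate (not isolated)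
33 | (1R,5S,7R)-7-(prop-2-en-1-yl)-1-[(2R)-1-(TBDPS-oxy)propan-2-yl]-6-azaspiro[4.5]decane | C[C@@H](CO[Si](c1ccccc1)(c1ccccc1)C(C)(C)C)[C@H]1CCC[C@@]12N[C@@H](CC=C)CCC2 | intermediate
34 | methyl 2-(bromomethyl)prop-2-enoate | C=C(CBr)C(=O)OC | starting material
35 | methyl 2-({(1R,5S,7R)-7-(prop-2-en-1-yl)-1-[(2R)-1-(TBDPS-oxy)propan-2-yl]-6-azaspiro[4.5]decan-6-yl}methyl)prop-2-enoate | C[C@@H](CO[Si](c1ccccc1)(c1ccccc1)C(C)(C)C)[C@H]1CCC[C@@]12N(CC(=C)C(=O)OC)[C@@H](CC=C)CCC2 | intermediate
36 | tricyclic methyl ester, C3 as CH2O-TBDPS (2R,15R,19S,23R) | C[C@@H](CO[Si](c1ccccc1)(c1ccccc1)C(C)(C)C)[C@H]1CCC[C@@]12N3CC(C(=O)OC)=CC[C@H]3CCC2 | intermediate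
37 | tricyclic hydroxy ester, C3 as CH2OH (2R,15R,19S,23R) | C[C@@H](CO)[C@H]1CCC[C@@]12N3CC(C(=O)OC)=CC[C@H]3CCC2 | intermediate
38 | tricyclic aldehyde, C3 as CHO (2R,15R,19S,23R) | C[C@@H](C=O)[C@H]1CCC[C@@]12N3CC(C(=O)OC)=CC[C@H]3CCC2 | intermediate
39 | dimethyl (1-diazo-2-oxopropyl)phosphonate | CC(=O)C(=[N+]=[N-])P(=O)(OC)OC | starting material
40 | tricyclic alkyne, C2–C3≡C4H (2R,15R,19S,23R) | C[C@@H](C#C)[C@H]1CCC[C@@]12N3CC(C(=O)OC)=CC[C@H]3CCC2 | intermediate
41 | but-3-yn-1-yl acetate | CC(=O)OCCC#C | starting material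
42 | (3E)-3-chloro-4-iodobut-3-en-1-yl acetate | CC(=O)OCC/C(Cl)=C\I | intermediate
43 | (3E)-3-chloro-5-oxopent-3-en-1-yl acetate | CC(=O)OCC/C(Cl)=C\C=O | intermediate
44 | methylzinc acetylide of 40 | C[C@@H](C#C[Zn]C)[C@H]1CCC[C@@]12N3CC(C(=O)OC)=CC[C@H]3CCC2 | intermediate (not isolated)
45 | propargylic alcohol: C5–OH, C9–OAc, methyl ester (2R,5S,15R,19S,23R; 6E) | C[C@@H](C#C[C@@H](O)/C=C(/Cl)CCOC(C)=O)[C@H]1CCC[C@@]12N3CC(C(=O)OC)=CC[C@H]3CCC2 | intermediate
46 | seco acid: C11 CO2H, C9–OH, C5–OH (2R,5S,15R,19S,23R; 6E) | C[C@@H](C#C[C@@H](O)/C=C(/Cl)CCO)[C@H]1CCC[C@@]12N3CC(C(=O)O)=CC[C@H]3CCC2 | intermediate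
47 | mixed anhydride of 46 with 2-methyl-6-nitrobenzoic acid | C[C@@H](C#C[C@@H](O)/C=C(/Cl)CCO)[C@H]1CCC[C@@]12N3CC(C(=O)OC(=O)c4c(C)cccc4[N+](=O)[O-])=CC[C@H]3CCC2 | intermediate (not isolated)
48 | alkyne macrolactone, C3≡C4 (2R,5S,15R,19S,23R; 6E) | C[C@H]1C#C[C@@H](O)/C=C(/Cl)CCOC(=O)C2=CC[C@H]3CCC[C@]4(CCC[C@H]14)N3C2 | intermediate
49 | target macrolactone (2S,5R,15R,19S,23R; 3Z,6E) | C[C@H]1/C=C\[C@@H](O)/C=C(/Cl)CCOC(=O)C2=CC[C@H]3CCC[C@]4(CCC[C@H]14)N3C2 | target

## Step count and least certain steps

Total: 28 steps. Longest linear sequence: 26 steps (steps 1–22 and 25–28, from cyclohex-2-en-1-one); steps 23–24 make the chloroenal.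

**Step 11 (key step).** The acyliminium ion has exits other than the 1,2-shift: ionisation or elimination at the tertiary C18 hydroxyl from the enecarbamate form, or competing migration of C17, because nothing but bond alignment and substitution separates the pathways. Fallback with known chemistry, from 19 back to 22: the neutral α-iminol rearrangement, a documented acid- or heat-promoted equilibration of α-hydroxy imines with α-amino ketones, is run with pyridinium p-toluenesulfonate in toluene at reflux in the presence of diallyl dicarbonate. The free spiro amino ketone F1 is the only species with an N–H, so it is converted to the carbamate as it forms, which drains the equilibrium and returns the route to 22.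

**Step 5.** Chair and boat transition states may not be well separated for a cyclohexenyl ester with a substituent on the central allyl carbon, which would erode the C2 configuration while C23 stays secure. Fallback from 6 back to 13: the alcohol is acetylated to the acetate F2 and rearranged (same Ireland–Claisen conditions) to the acetic acid F3, which has no C2 centre. F3 is attached to (R)-4-benzyl-oxazolidin-2-one (pivaloyl chloride, Et3N, then the lithiated auxiliary) to give the imide F4. Evans methylation (NaN(SiMe3)2, MeI) gives the methylated imide F5 under auxiliary control, and LiBH4 releases the primary alcohol F6. Hydroboration–oxidation of F6 as in step 6 gives 13.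

**Step 10.** Oxygen may enter C18 from both faces, or at C20, since the radical chain is guided only by the neighbouring branch. Fallback from 15 back to 19: the more substituted silyl enol ether F7 is made under equilibrating conditions (Me3SiCl, NaI, Et3N, MeCN) and oxidised with m-chloroperbenzoic acid (Rubottom oxidation, epoxidation anti to the branch) to the α-hydroxy ketone F8. Removal of the Boc group (CF3CO2H, then NaHCO3) lets the amine condense to 19.

**Step 17.** The allyl ketimine may drift into conjugation under the basic elimination, or hydride may add from both faces. Fallback from 28 back to 33, generating the C15=N bond under acid instead of base: the aldimine is oxidised (NaClO2, NaH2PO4, 2-methylbut-2-ene) to the lactam F9, which is converted (Boc2O, 4-(dimethylamino)pyridine) to the N-Boc lactam F10. Allylmagnesium bromide at −78 °C opens F10 to the keto carbamate F11. CF3CO2H then forms the cyclic iminium ion, which NaBH4 reduces in the same flask to 33.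

**Step 25.** The ligand alone controls C5, and a β-chloroenal is an untested partner, so facial selectivity may be low or reversed. Fallback from 40 and 43 back to 46: the addition is run without the chiral ligand, the two C5 epimers (diastereomers, separable by chromatography) are parted, and the unwanted 5R alcohol F12 is inverted under Mitsunobu conditions (4-nitrobenzoic acid, PPh3, diisopropyl azodicarboxylate) to the 5S nitrobenzoate F13. The LiOH treatment of step 26 cleaves this ester together with the acetate and the methyl ester and gives 46.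

**Step 27.** The free C5 hydroxyl may be acylated intermolecularly (oligomers), or the alkyne-containing ring may close slowly. Fallback from 45 back to 48: the C5 hydroxyl is silylated (tBuMe2SiOTf, 2,6-lutidine) to the silyl ether F14. LiOH gives the hydroxy acid F15, and the same lactonisation through the mixed anhydride F16 gives the silyl macrolactone F17. HF·pyridine then returns the route to 48.

## Further compounds

F1 | step 11 | (1R,5R)-1-[(2R)-1-(TBDPS-oxy)propan-2-yl]-6-azaspiro[4.5]decan-10-one | C[C@@H](CO[Si](c1ccccc1)(c1ccccc1)C(C)(C)C)[C@H]1CCC[C@@]12NCCCC2=O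
F2 | step 5 | (1R)-2-{3-[(tert-butoxycarbonyl)amino]propyl}cyclohex-2-en-1-yl acetate | CC(=O)O[C@@H]1CCCC=C1CCCNC(=O)OC(C)(C)C
F3 | step 5 | 2-[(1R)-2-{3-[(tert-butoxycarbonyl)amino]propyl}cyclohex-2-en-1-yl]acetic acid | OC(=O)C[C@H]1CCCC=C1CCCNC(=O)OC(C)(C)C
F4 | step 5 | (4R)-4-benzyl-3-{2-[(1R)-2-{3-[(tert-butoxycarbonyl)amino]propyl}cyclohex-2-en-1-yl]acetyl}-1,3-oxazolidin-2-one | O=C1N(C(=O)C[C@H]2CCCC=C2CCCNC(=O)OC(C)(C)C)[C@H](Cc3ccccc3)CO1
F5 | step 5 | (4R)-4-benzyl-3-{(2R)-2-[(1R)-2-{3-[(tert-butoxycarbonyl)amino]propyl}cyclohex-2-en-1-yl]propanoyl}-1,3-oxazolidin-2-one | O=C1N(C(=O)[C@H](C)[C@H]2CCCC=C2CCCNC(=O)OC(C)(C)C)[C@H](Cc3ccccc3)CO1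
F6 | step 5 | tert-butyl N-(3-{(6R)-6-[(2R)-1-hydroxypropan-2-yl]cyclohex-1-en-1-yl}propyl)carbamate | C[C@@H](CO)[C@H]1CCCC=C1CCCNC(=O)OC(C)(C)C
F7 | step 10 | trimethylsilyl enol ether of 15 (C18=C19) | C[C@@H](CO[Si](c1ccccc1)(c1ccccc1)C(C)(C)C)[C@H]1CCCC(O[Si](C)(C)C)=C1CCCNC(=O)OC(C)(C)C
F8 | step 10 | α-hydroxy ketone: 15 with hydroxyl at C18, anti to the C2 branch | C[C@@H](CO[Si](c1ccccc1)(c1ccccc1)C(C)(C)C)[C@H]1CCCC(=O)[C@@]1(O)CCCNC(=O)OC(C)(C)C
F9 | step 17 | (1R,5S)-1-[(2R)-1-(TBDPS-oxy)propan-2-yl]-6-azaspiro[4.5]decan-7-one | C[C@@H](CO[Si](c1ccccc1)(c1ccccc1)C(C)(C)C)[C@H]1CCC[C@@]12NC(=O)CCC2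
F10 | step 17 | tert-butyl (1R,5S)-7-oxo-1-[(2R)-1-(TBDPS-oxy)propan-2-yl]-6-azaspiro[4.5]decane-6-carboxylate | C[C@@H](CO[Si](c1ccccc1)(c1ccccc1)C(C)(C)C)[C@H]1CCC[C@@]12N(C(=O)OC(C)(C)C)C(=O)CCC2
F11 | step 17 | keto carbamate: Boc-amino cyclopentane with a 4-oxohept-6-enyl chain at C19 | C[C@@H](CO[Si](c1ccccc1)(c1ccccc1)C(C)(C)C)[C@H]1CCC[C@@]1(CCCC(=O)CC=C)NC(=O)OC(C)(C)C
F12 | step 25 | C5 epimer of 45 (5R) | C[C@@H](C#C[C@H](O)/C=C(/Cl)CCOC(C)=O)[C@H]1CCC[C@@]12N3CC(C(=O)OC)=CC[C@H]3CCC2
F13 | step 25 | 4-nitrobenzoate of 45 (5S) | C[C@@H](C#C[C@@H](OC(=O)c4ccc([N+](=O)[O-])cc4)/C=C(/Cl)CCOC(C)=O)[C@H]1CCC[C@@]12N3CC(C(=O)OC)=CC[C@H]3CCC2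
F14 | step 27 | C5 tert-butyldimethylsilyl ether of 45 | C[C@@H](C#C[C@@H](O[Si](C)(C)C(C)(C)C)/C=C(/Cl)CCOC(C)=O)[C@H]1CCC[C@@]12N3CC(C(=O)OC)=CC[C@H]3CCC2
F15 | step 27 | C5 silyl ether of seco acid 46 | C[C@@H](C#C[C@@H](O[Si](C)(C)C(C)(C)C)/C=C(/Cl)CCO)[C@H]1CCC[C@@]12N3CC(C(=O)O)=CC[C@H]3CCC2
F16 | step 27 | mixed anhydride of F15 with 2-methyl-6-nitrobenzoic acid | C[C@@H](C#C[C@@H](O[Si](C)(C)C(C)(C)C)/C=C(/Cl)CCO)[C@H]1CCC[C@@]12N3CC(C(=O)OC(=O)c4c(C)cccc4[N+](=O)[O-])=CC[C@H]3CCC2
F17 | step 27 | C5 silyl ether of alkyne macrolactone 48 | C[C@H]1C#C[C@@H](O[Si](C)(C)C(C)(C)C)/C=C(/Cl)CCOC(=O)C2=CC[C@H]3CCC[C@]4(CCC[C@H]14)N3C2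
A1 | alternative 1 | 3-{(1R)-1-[(1S,2R)-2-(4-pivaloyloxybutyl)cyclopentyl]ethyl}-1,4,2-dioxazol-5-one (configured as in the SMILES) | C[C@@H](C1=NOC(=O)O1)[C@H]2CCC[C@@H]2CCCCOC(=O)C(C)(C)C
A2 | alternative 1 | cis-fused bicyclic γ-lactam with N24 on C19 | C[C@H]1C(=O)N[C@]2(CCCCOC(=O)C(C)(C)C)CCC[C@H]12
A3 | alternative 2 | C15=N24 imine carrying the C9 ester of 2,5-dihydrothiophene-3-carboxylic acid 1,1-dioxide and the C5 silyl ether | C[C@@H](/C=C\[C@@H](O[Si](C)(C)C(C)(C)C)/C=C(/Cl)CCOC(=O)C1=CCS(=O)(=O)C1)[C@H]2CCC[C@]23CCCC=N3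
A4 | alternative 2 | C5 tert-butyldimethylsilyl ether of the target | C[C@H]1/C=C\[C@@H](O[Si](C)(C)C(C)(C)C)/C=C(/Cl)CCOC(=O)C2=CC[C@H]3CCC[C@]4(CCC[C@H]14)N3C2
A5 | alternative 3 | ring A enecarbamate with N-tethered vinyl sulfone | COC(=O)N(CCC(=C)S(=O)(=O)c1ccccc1)C2=CCC[C@@H]2[C@@H](C)CO[Si](C)(C)C(C)(C)C
A6 | alternative 3 | spirocyclic carbamate sulfone (C17 epimers) | COC(=O)N1CCC(S(=O)(=O)c2ccccc2)C[C@]13CCC[C@@H]3[C@@H](C)CO[Si](C)(C)C(C)(C)C
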